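**Plan**
1. Cuts (retrosynthetic order): silyl ethers; C1–C10 oxirane (from the ring E‑olefin); the Cα–CH2 bond of the inner butenoate (giving macrocyclic (Z)‑2‑bromobut‑2‑enoate 31 and iodomethyl ester 40); the C8–O ester; C3–C4 (ring); C7–C11 and C11=C13 (lactone); C6–C7.
2. Forward order: C6–C7 by alkenylzinc addition; C7/C8 oxirane; γ‑lactone by a tethered phosphonoacetate that opens the oxirane at C7, then methylenation; ten‑membered carbocycle by Ni/Cr closure of C3–C4; O8 acylation; side‑chain union; C1/C10 oxirane last.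
3. Feature that allows the union: the inner acyl group is a but‑2‑enoate whose sp2 Cα carries a CH2 bound only to an acyloxy oxygen (no β‑hydrogen; the O=C–O–CH2–Zn unit can form a five‑membered chelate). A (Z)‑α‑bromo‑enoate and an (acyloxymethyl)zinc iodide can therefore be joined by sp2–sp3 cross‑coupling with retention of geometry.
4. Stereocentres: C6, C7 and C8 come from one Sharpless kinetic resolution/epoxidation (D‑(−)‑DIPT) plus SN2 inversion at C7; C3 from oxidation followed by CBS reduction; C1 and C10 from peripheral peracid attack on the ring E‑olefin.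
5. Olefin geometry: 4Z from hydroalumination–iodination; 1(10)E from a stabilised Wittig reaction; inner E from the (Z)‑bromo‑enal; outer E from Baylis–Hillman acetate transposition.

Key step: step 27

Remark on numbering: germacrane numbering is used for the macrocycles (ring C1–C10, lactone carbons C11–C13, C14 on C10, C15 on C4). In this numbering the target is the (1R,3S,6R,7R,8R,10R)‑1,10‑epoxy‑3‑hydroxy‑12,6‑olide with the diester chain on O8.

**Route**

Step 1
Reactants: 1 but‑2‑yn‑1‑ol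
Product: 3 (Z)‑3‑iodobut‑2‑en‑1‑ol, via sodium vinylalanate 2 (not isolated)
Conditions: Red‑Al, THF, 0 °C to rt; then I2, −78 to 0 °C
Reagents that add atoms: iodine, II
Why: Alkoxide‑directed trans‑hydroalumination of the propargylic alcohol places aluminium at C3 in a five‑membered alanate, and iodinolysis with retention (hydroalumination–iodination) should give the Z‑iodoalkene that later becomes the 4Z ring olefin.

Step 2
Reactants: 3 (Z)‑3‑iodobut‑2‑en‑1‑ol
Product: 4 (Z)‑3‑iodobut‑2‑enal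
Conditions: activated MnO2, CH2Cl2, rt
Reagents that add atoms: none
Why: Allylic alcohol oxidation with manganese dioxide is neutral and should leave the iodoalkene geometry untouched.

Step 3
Reactants: 5 3‑[(tert‑butyldimethylsilyl)oxy]propanal; 6 ethyl 2‑(triphenylphosphoranylidene)propanoate
Product: 7 ethyl (E)‑5‑[(tert‑butyldimethylsilyl)oxy]‑2‑methylpent‑2‑enoate
Conditions: CH2Cl2, rt
Reagents that add atoms: none
Why: The Wittig reaction of a stabilised α‑methyl ylide with an unbranched aldehyde is E‑selective and sets the trisubstituted olefin that becomes C1=C10.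

Step 4
Reactants: 7 ethyl (E)‑5‑[(tert‑butyldimethylsilyl)oxy]‑2‑methylpent‑2‑enoate
Product: 8 (E)‑5‑[(tert‑butyldimethylsilyl)oxy]‑2‑methylpent‑2‑en‑1‑ol
Conditions: DIBAL‑H (2.2 equiv), CH2Cl2, −78 °C; Rochelle salt work‑up
Reagents that add atoms: none
Why: DIBAL‑H 1,2‑reduction of the enoate gives the allylic alcohol without touching the olefin geometry or the silyl ether.

Step 5
Reactants: 8 (E)‑5‑[(tert‑butyldimethylsilyl)oxy]‑2‑methylpent‑2‑en‑1‑ol
Product: 9 {[(E)‑5‑bromo‑4‑methylpent‑3‑en‑1‑yl]oxy}(tert‑butyl)dimethylsilane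
Conditions: CBr4, PPh3, CH2Cl2, 0 °C
Reagents that add atoms: carbon tetrabromide, BrC(Br)(Br)Br
Why: The Appel bromination converts the primary allylic alcohol into the bromide under neutral conditions without allylic transposition.

Step 6
Reactants: 9 {[(E)‑5‑bromo‑4‑methylpent‑3‑en‑1‑yl]oxy}(tert‑butyl)dimethylsilane; 10 ethynyltrimethylsilane
Product: 11 tert‑butyldimethyl{[(E)‑4‑methyl‑7‑(trimethylsilyl)hept‑3‑en‑6‑yn‑1‑yl]oxy}silane
Conditions: CuI, K2CO3, NaI, DMF, rt
Reagents that add atoms: none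
Why: Copper(I)‑mediated SN2 coupling of a terminal alkyne with a primary allylic bromide should give the skipped enyne with retention of the E‑olefin.

Step 7
Reactants: 11 tert‑butyldimethyl{[(E)‑4‑methyl‑7‑(trimethylsilyl)hept‑3‑en‑6‑yn‑1‑yl]oxy}silane
Product: 12 tert‑butyldimethyl{[(E)‑4‑methylhept‑3‑en‑6‑yn‑1‑yl]oxy}silane
Conditions: K2CO3 (cat.), MeOH, rt
Reagents that add atoms: none
Why: Protodesilylation of the alkynylsilane with methanolic carbonate leaves the alkyl silyl ether intact.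

Step 8
Reactants: 12 tert‑butyldimethyl{[(E)‑4‑methylhept‑3‑en‑6‑yn‑1‑yl]oxy}silane; 4 (Z)‑3‑iodobut‑2‑enal
Product: 15 rac‑(2Z,5E,8E)‑11‑[(tert‑butyldimethylsilyl)oxy]‑2‑iodo‑8‑methylundeca‑2,5,8‑trien‑4‑ol, via alkenylzirconocene chloride 13 (not isolated), via alkenyl(methyl)zinc 14 (not isolated)
Conditions: Cp2Zr(H)Cl, CH2Cl2, rt; Me2Zn, −65 °C; then 4, 0 °C
Reagents that add atoms: none
Why: Syn, terminal‑selective hydrozirconation of the alkyne with the Schwartz reagent, zirconium‑to‑zinc transmetalation and 1,2‑addition to the enal form the C6–C7 bond as the E‑allylic alcohol, and C6 is left racemic because the next step resolves it.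

Step 9
Reactants: 15 rac‑(2Z,5E,8E)‑11‑[(tert‑butyldimethylsilyl)oxy]‑2‑iodo‑8‑methylundeca‑2,5,8‑trien‑4‑ol
Product: 16 (1R,2Z)‑1‑{(2R,3R)‑3‑[(E)‑5‑{[tert‑butyl(dimethyl)silyl]oxy}‑2‑methylpent‑2‑en‑1‑yl]oxiran‑2‑yl}‑3‑iodobut‑2‑en‑1‑ol
Conditions: Ti(OiPr)4, D‑(−)‑DIPT, t‑BuOOH (0.6 equiv), 4 Å MS, CH2Cl2, −20 °C
Reagents that add atoms: tert‑butyl hydroperoxide, CC(C)(C)OO
Why: In this Sharpless kinetic resolution D‑(−)‑DIPT should epoxidise only the (4S)‑enantiomer at its E‑disubstituted allylic olefin, on the tartrate‑dictated face and erythro to the carbinol, which fixes C6, C7 and C8 together, while the cis‑substituted iodoalkene and the isolated trisubstituted olefin stay inert.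

Step 10
Reactants: 16 epoxy alcohol; 17 (diethoxyphosphoryl)acetic acid
Product: 18 (1R,2Z)‑1‑{(2S,3R)‑3‑[(E)‑5‑{[tert‑butyl(dimethyl)silyl]oxy}‑2‑methylpent‑2‑en‑1‑yl]oxiran‑2‑yl}‑3‑iodobut‑2‑en‑1‑yl (diethoxyphosphoryl)acetate
Conditions: DCC, DMAP (cat.), CH2Cl2, 0 °C to rt
Reagents that add atoms: none
Why: Steglich esterification with retention at C6 installs the phosphonoacetate tether on O6.

Step 11
Reactants: 18 epoxy phosphonoacetate
Product: 20 (4R,5S)‑4‑[(1R,3E)‑6‑{[tert‑butyl(dimethyl)silyl]oxy}‑1‑hydroxy‑3‑methylhex‑3‑en‑1‑yl]‑5‑[(Z)‑2‑iodoprop‑1‑en‑1‑yl]‑3‑methylideneoxolan‑2‑one, via α‑phosphono lactone 19 (not isolated)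
Conditions: KOtBu (1.05 equiv), THF, 0 °C to rt; then (CH2O)n, 0 °C to rt
Reagents that add atoms: formaldehyde (as paraformaldehyde), C=O
Why: The phosphonoacetate carbanion should open the adjacent oxirane at C7 in a 5‑exo‑tet SN2 step (inversion at C7, C8–O retained, the tether making C7 rather than C8 reachable) to give the trans‑lactone, whose phosphonate carbanion then undergoes Horner–Wadsworth–Emmons methylenation with formaldehyde, the tethered form of the known phosphonoacetate–epoxide lactone annulation.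

Step 12
Reactants: 20 silyl ether lactone
Product: 21 (4R,5S)‑4‑[(1R,3E)‑1,6‑dihydroxy‑3‑methylhex‑3‑en‑1‑yl]‑5‑[(Z)‑2‑iodoprop‑1‑en‑1‑yl]‑3‑methylideneoxolan‑2‑one
Conditions: HF·pyridine, pyridine, THF, 0 °C to rt
Reagents that add atoms: none
Why: Buffered fluoride cleavage of the primary TBS ether is tolerated by the methylene lactone and the iodoalkene.

Step 13
Reactants: 21 diol
Product: 22 (3E,6R)‑6‑hydroxy‑6‑{(2S,3R)‑2‑[(Z)‑2‑iodoprop‑1‑en‑1‑yl]‑4‑methylidene‑5‑oxooxolan‑3‑yl}‑4‑methylhex‑3‑enal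
Conditions: TEMPO (10 mol %), PhI(OAc)2, CH2Cl2, rt
Reagents that add atoms: none
Why: The TEMPO/iodine(III) oxidation is selective for the primary alcohol over the hindered secondary C8 carbinol and is non‑basic, so the β,γ‑unsaturated aldehyde should not move into conjugation.

Step 14
Reactants: 22 hydroxy aldehyde
Product: 23 (6R,7R,8R)‑3,8‑dihydroxygermacra‑1(10)E,4Z,11(13)‑trien‑12,6‑olide (both C3 epimers)
Conditions: CrCl2 (10 equiv), NiCl2 (2 mol %), DMSO, rt, slow addition, 2 mM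
Reagents that add atoms: none
Why: In the Nozaki–Hiyama–Kishi macrocyclisation nickel inserts into the C(sp2)–I bond and the configurationally stable Z‑alkenylchromium adds to the aldehyde, closing the ten‑membered ring at C3–C4 with the 4Z olefin intact, while C3 is deliberately left uncontrolled and is set in steps 15 and 19.

Step 15
Reactants: 23 macrocyclic diol
Product: 24 (6R,7R,8R)‑8‑hydroxy‑3‑oxogermacra‑1(10)E,4Z,11(13)‑trien‑12,6‑olide
Conditions: activated MnO2, CH2Cl2, rt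
Reagents that add atoms: none
Why: Manganese dioxide oxidises only the allylic C3 carbinol (C8–OH is not allylic) and so converges both C3 epimers onto one Z‑enone.

Step 16
Reactants: 25 (E)‑but‑2‑enal
Product: 27 (Z)‑2‑bromobut‑2‑enal, via 2,3‑dibromobutanal 26 (not isolated)
Conditions: Br2, CH2Cl2, −20 to 0 °C; then Et3N, 0 °C to rt
Reagents that add atoms: bromine, BrBr
Why: Bromine addition followed by dehydrobromination through the enol(ate) should give the thermodynamically preferred Z‑bromo‑enal with CHO trans to CH3.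

Step 17
Reactants: 27 (Z)‑2‑bromobut‑2‑enal
Product: 28 (Z)‑2‑bromobut‑2‑enoic acid
Conditions: NaClO2, NaH2PO4, 2‑methylbut‑2‑ene, t‑BuOH/H2O, 0 °C to rt
Reagents that add atoms: sodium chlorite, [Na+].[O-]Cl=O
Why: The Pinnick oxidation converts the enal into the acid without disturbing the bromoalkene geometry.

Step 18
Reactants: 24 hydroxy enone; 28 (Z)‑2‑bromobut‑2‑enoic acid
Product: 29 (6R,7R,8R)‑8‑{[(Z)‑2‑bromobut‑2‑enoyl]oxy}‑3‑oxogermacra‑1(10)E,4Z,11(13)‑trien‑12,6‑olide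
Conditions: DCC, DMAP (0.2 equiv), CH2Cl2, 0 °C
Reagents that add atoms: none
Why: Steglich esterification acylates the only free hydroxyl (O8), so no protecting group is needed to tell O3 from O8.

Step 19
Reactants: 29 bromoester enone
Product: 30 (3S,6R,7R,8R)‑8‑{[(Z)‑2‑bromobut‑2‑enoyl]oxy}‑3‑hydroxygermacra‑1(10)E,4Z,11(13)‑trien‑12,6‑olide
Conditions: (R)‑2‑methyl‑CBS‑oxazaborolidine, catecholborane, toluene/CH2Cl2, −78 °C
Reagents that add atoms: none
Why: In the Corey–Bakshi–Shibata reduction the (R)‑catalyst treats the alkenyl carbon C4 as the large and C2H2 as the small ketone substituent and should deliver hydride to give the 3S allylic alcohol under reagent control, with enoates and lactone untouched at −78 °C.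

Step 20
Reactants: 30 allylic alcohol
Product: 31 (3S,6R,7R,8R)‑8‑{[(Z)‑2‑bromobut‑2‑enoyl]oxy}‑3‑[(triethylsilyl)oxy]germacra‑1(10)E,4Z,11(13)‑trien‑12,6‑olide
Conditions: TESOTf, 2,6‑lutidine, CH2Cl2, −78 °C
Reagents that add atoms: triethylsilyl trifluoromethanesulfonate, CC[Si](CC)(CC)OS(=O)(=O)C(F)(F)F
Why: Silyl triflate silylation protects the hindered allylic alcohol so that it neither consumes the zinc reagent nor directs the later epoxidation.

Step 21
Reactants: 32 tert‑butyl prop‑2‑enoate; 33 {[tert‑butyl(dimethyl)silyl]oxy}acetaldehyde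
Product: 34 tert‑butyl 4‑{[tert‑butyl(dimethyl)silyl]oxy}‑3‑hydroxy‑2‑methylidenebutanoate (racemic)
Conditions: DABCO (1 equiv), 1,4‑dioxane/H2O, rt
Reagents that add atoms: none
Why: The Morita–Baylis–Hillman reaction of the acrylate with the activated α‑silyloxy aldehyde gives the adduct, whose racemic stereocentre is destroyed in step 23.

Step 22
Reactants: 34 Baylis–Hillman alcohol
Product: 35 tert‑butyl 3‑acetoxy‑4‑{[tert‑butyl(dimethyl)silyl]oxy}‑2‑methylidenebutanoate (racemic)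
Conditions: Ac2O, Et3N, DMAP (cat.), CH2Cl2, 0 °C
Reagents that add atoms: acetic anhydride, CC(=O)OC(C)=O
Why: DMAP‑catalysed acetylation of the secondary alcohol proceeds under standard conditions.

Step 23
Reactants: 35 Baylis–Hillman acetate
Product: 36 tert‑butyl (E)‑2‑(acetoxymethyl)‑4‑{[tert‑butyl(dimethyl)silyl]oxy}but‑2‑enoate
Conditions: DABCO (0.3 equiv), THF, 65 °C
Reagents that add atoms: none
Why: DABCO‑mediated SN2′–SN2′ 1,3‑transposition of the Baylis–Hillman acetate equilibrates to the conjugated trisubstituted olefin, whose thermodynamic E isomer has the ester trans to CH2OTBS.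

Step 24
Reactants: 36 tert‑butyl ester
Product: 38 (E)‑2‑(acetoxymethyl)‑4‑{[tert‑butyl(dimethyl)silyl]oxy}but‑2‑enoic acid, via trimethylsilyl ester 37 (not isolated)
Conditions: TMSOTf, 2,6‑lutidine, CH2Cl2, 0 °C; aqueous work‑up at pH 5
Reagents that add atoms: none
Why: Silyl‑triflate‑mediated tert‑butyl ester cleavage (loss of isobutene to the silyl ester, hydrolysed on work‑up) spares the TBS ether and the allylic acetate, which acid or hydroxide would not.

Step 25
Reactants: 38 acid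
Product: 39 chloromethyl (E)‑2‑(acetoxymethyl)‑4‑{[tert‑butyl(dimethyl)silyl]oxy}but‑2‑enoate
Conditions: Cs2CO3 (0.55 equiv), BrCH2Cl (10 equiv), DMF, rt, dark
Reagents that add atoms: bromochloromethane, ClCBr
Why: Carboxylate O‑alkylation with excess bromochloromethane displaces bromide selectively and gives the chloromethyl ester.

Step 26
Reactants: 39 chloromethyl ester
Product: 40 iodomethyl (E)‑2‑(acetoxymethyl)‑4‑{[tert‑butyl(dimethyl)silyl]oxy}but‑2‑enoate
Conditions: NaI, acetone, rt, dark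
Reagents that add atoms: sodium iodide, [Na+].[I-]
Why: Finkelstein halide exchange gives the iodide needed for zinc insertion.

Step 27
Reactants: 31 macrocyclic (Z)‑2‑bromobut‑2‑enoate; 40 iodomethyl ester
Product: 42 (3S,6R,7R,8R)‑8‑({(E)‑2‑[({(E)‑2‑(acetoxymethyl)‑4‑[(tert‑butyldimethylsilyl)oxy]but‑2‑enoyl}oxy)methyl]but‑2‑enoyl}oxy)‑3‑[(triethylsilyl)oxy]germacra‑1(10)E,4Z,11(13)‑trien‑12,6‑olide, via acyloxymethylzinc iodide 41 (not isolated)
Conditions: 40, Zn dust (activated with BrCH2CH2Br/TMSCl), THF, 10 °C; then 31, Pd2(dba)3 (2.5 mol %), SPhos (10 mol %), THF, 0 °C to rt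
Reagents that add atoms: none
Why: This is a Negishi cross‑coupling in which zinc inserts into the activated C–I bond of 40 to give the carbonyl‑chelated (acyloxymethyl)zinc iodide 41, Pd(0) adds oxidatively to the C(sp2)–Br bond of 31, the CH2 group passes from zinc to palladium and reductive elimination forms the Cα–CH2 bond. The closest known reaction types are the use of (pivaloyloxymethyl)zinc iodide as a hydroxymethyl‑anion equivalent and the Negishi alkylation of (Z)‑2‑bromoalk‑2‑enoates with alkylzinc halides. No ring is closed and no stereocentre is made; the E geometry of the inner trisubstituted olefin is controlled by the Z configuration of the bromide in 31, because oxidative addition and reductive elimination both occur with retention at the alkenyl carbon. The step needs chemoselectivity for the alkenyl bromide over the two allylic carboxylates (π‑allyl formation), over Heck insertion into the 11(13)‑methylene lactone and over the ester carbonyls; the electron‑poor α‑bromo‑enoate should add fastest to Pd(0) at 0 °C, the bulky biarylphosphine speeds transmetalation and reductive elimination, and alkylzinc halides do not add to esters or enoates without copper. The zinc reagent has no β‑hydrogen, so β‑hydride elimination cannot compete, and the acid‑sensitive oxirane is introduced only afterwards so that it never meets Lewis‑acidic zinc salts.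

Step 28
Reactants: 42 coupled triene
Product: 43 (1R,3S,6R,7R,8R,10R)‑1,10‑epoxide of 42 (3‑O‑triethylsilyl, 4′‑O‑tert‑butyldimethylsilyl derivative of the target)
Conditions: mCPBA (1.1 equiv), NaHCO3, CH2Cl2, −20 to 0 °C
Reagents that add atoms: 3‑chloroperoxybenzoic acid, OOC(=O)c1cccc(Cl)c1
Why: In this Prilezhaev epoxidation C1=C10 is the only electron‑rich, unhindered olefin (C4=C5 has two allylic C–O bonds and the OTES group beside it, the other three are conjugated to carbonyls), and attack on the exposed outer face of the ring E‑olefin should give the 1β,10α (1R,10R) oxirane found in the natural 1(10)‑epoxy‑heliangolides.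

Step 29
Reactants: 43 bis‑silyl ether
Product: 44 target, (1R,3S,6R,7R,8R,10R)‑8‑({(E)‑2‑[({(E)‑2‑(acetoxymethyl)‑4‑hydroxybut‑2‑enoyl}oxy)methyl]but‑2‑enoyl}oxy)‑1,10‑epoxy‑3‑hydroxygermacra‑4Z,11(13)‑dien‑12,6‑olide
Conditions: HF·pyridine, pyridine, THF, 0 °C to rt
Reagents that add atoms: none
Why: Buffered fluoride desilylation removes the triethylsilyl and the primary TBS ether in one operation while the esters, the oxirane and the methylene lactone should survive at this pH.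

**Compound list**
1 | but‑2‑yn‑1‑ol | CC#CCO | starting material
2 | sodium vinylalanate (cyclic alkoxy‑alkenyl aluminate from 1) | [Na+].COCCO[Al-]1(OCCOC)OC/C=C1/C | intermediate
3 | (Z)‑3‑iodobut‑2‑en‑1‑ol | C/C(I)=C/CO | intermediate
4 | (Z)‑3‑iodobut‑2‑enal | C/C(I)=C/C=O | intermediate
5 | 3‑[(tert‑butyldimethylsilyl)oxy]propanal | O=CCCO[Si](C)(C)C(C)(C)C | starting material
6 | ethyl 2‑(triphenylphosphoranylidene)propanoate | CCOC(=O)C(C)=P(c1ccccc1)(c1ccccc1)c1ccccc1 | starting material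
7 | ethyl (E)‑5‑[(tert‑butyldimethylsilyl)oxy]‑2‑methylpent‑2‑enoate | CCOC(=O)/C(C)=C/CCO[Si](C)(C)C(C)(C)C | intermediate
8 | (E)‑5‑[(tert‑butyldimethylsilyl)oxy]‑2‑methylpent‑2‑en‑1‑ol | OC/C(C)=C/CCO[Si](C)(C)C(C)(C)C | intermediate
9 | {[(E)‑5‑bromo‑4‑methylpent‑3‑en‑1‑yl]oxy}(tert‑butyl)dimethylsilane | BrC/C(C)=C/CCO[Si](C)(C)C(C)(C)C | intermediate
10 | ethynyltrimethylsilane | C#C[Si](C)(C)C | starting material
11 | tert‑butyldimethyl{[(E)‑4‑methyl‑7‑(trimethylsilyl)hept‑3‑en‑6‑yn‑1‑yl]oxy}silane | C[Si](C)(C)C#CC/C(C)=C/CCO[Si](C)(C)C(C)(C)C | intermediate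
12 | tert‑butyldimethyl{[(E)‑4‑methylhept‑3‑en‑6‑yn‑1‑yl]oxy}silane | C#CC/C(C)=C/CCO[Si](C)(C)C(C)(C)C | intermediate
13 | alkenylzirconocene chloride from 12 | Cl[Zr](/C=C/C/C(C)=C/CCO[Si](C)(C)C(C)(C)C)(C1C=CC=C1)C1C=CC=C1 | intermediate
14 | alkenyl(methyl)zinc from 13 | C[Zn]/C=C/C/C(C)=C/CCO[Si](C)(C)C(C)(C)C | intermediate
15 | rac‑(2Z,5E,8E)‑11‑[(tert‑butyldimethylsilyl)oxy]‑2‑iodo‑8‑methylundeca‑2,5,8‑trien‑4‑ol | C/C(I)=C/C(O)/C=C/C/C(C)=C/CCO[Si](C)(C)C(C)(C)C | intermediate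
16 | (1R,2Z)‑1‑{(2R,3R)‑3‑[(E)‑5‑{[tert‑butyl(dimethyl)silyl]oxy}‑2‑methylpent‑2‑en‑1‑yl]oxiran‑2‑yl}‑3‑iodobut‑2‑en‑1‑ol | C/C(I)=C/[C@@H](O)[C@H]1O[C@@H]1C/C(C)=C/CCO[Si](C)(C)C(C)(C)C | intermediate
17 | (diethoxyphosphoryl)acetic acid | CCOP(=O)(CC(=O)O)OCC | starting material
18 | (diethoxyphosphoryl)acetate of 16 | C/C(I)=C/[C@@H](OC(=O)CP(=O)(OCC)OCC)[C@H]1O[C@@H]1C/C(C)=C/CCO[Si](C)(C)C(C)(C)C | intermediate
19 | α‑phosphono lactone (C11 epimers) | CCOP(=O)(OCC)C1C(=O)O[C@H](/C=C(/C)I)[C@H]1[C@H](O)C/C(C)=C/CCO[Si](C)(C)C(C)(C)C | intermediate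
20 | (4R,5S)‑4‑[(1R,3E)‑6‑{[tert‑butyl(dimethyl)silyl]oxy}‑1‑hydroxy‑3‑methylhex‑3‑en‑1‑yl]‑5‑[(Z)‑2‑iodoprop‑1‑en‑1‑yl]‑3‑methylideneoxolan‑2‑one | C=C1C(=O)O[C@H](/C=C(/C)I)[C@H]1[C@H](O)C/C(C)=C/CCO[Si](C)(C)C(C)(C)C | intermediate
21 | (4R,5S)‑4‑[(1R,3E)‑1,6‑dihydroxy‑3‑methylhex‑3‑en‑1‑yl]‑5‑[(Z)‑2‑iodoprop‑1‑en‑1‑yl]‑3‑methylideneoxolan‑2‑one | C=C1C(=O)O[C@H](/C=C(/C)I)[C@H]1[C@H](O)C/C(C)=C/CCO | intermediate
22 | (3E,6R)‑6‑hydroxy‑6‑{(2S,3R)‑2‑[(Z)‑2‑iodoprop‑1‑en‑1‑yl]‑4‑methylidene‑5‑oxooxolan‑3‑yl}‑4‑methylhex‑3‑enal | C=C1C(=O)O[C@H](/C=C(/C)I)[C@H]1[C@H](O)C/C(C)=C/CC=O | intermediate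
23 | (6R,7R,8R)‑3,8‑dihydroxygermacra‑1(10)E,4Z,11(13)‑trien‑12,6‑olide (C3 epimers) | C=C1C(=O)O[C@@H]2/C=C(/C)C(O)C/C=C(\C)C[C@@H](O)[C@@H]12 | intermediate
24 | (6R,7R,8R)‑8‑hydroxy‑3‑oxogermacra‑1(10)E,4Z,11(13)‑trien‑12,6‑olide | C=C1C(=O)O[C@@H]2/C=C(/C)C(=O)C/C=C(\C)C[C@@H](O)[C@@H]12 | intermediate
25 | (E)‑but‑2‑enal | C/C=C/C=O | starting material
26 | 2,3‑dibromobutanal (racemic diastereomers) | CC(Br)C(Br)C=O | intermediate
27 | (Z)‑2‑bromobut‑2‑enal | C/C=C(\Br)C=O | intermediate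
28 | (Z)‑2‑bromobut‑2‑enoic acid | C/C=C(\Br)C(=O)O | intermediate
29 | (6R,7R,8R)‑8‑{[(Z)‑2‑bromobut‑2‑enoyl]oxy}‑3‑oxogermacra‑1(10)E,4Z,11(13)‑trien‑12,6‑olide | C=C1C(=O)O[C@@H]2/C=C(/C)C(=O)C/C=C(\C)C[C@@H](OC(=O)/C(Br)=C/C)[C@@H]12 | intermediate
30 | (3S,6R,7R,8R)‑8‑{[(Z)‑2‑bromobut‑2‑enoyl]oxy}‑3‑hydroxygermacra‑1(10)E,4Z,11(13)‑trien‑12,6‑olide | C=C1C(=O)O[C@@H]2/C=C(/C)[C@@H](O)C/C=C(\C)C[C@@H](OC(=O)/C(Br)=C/C)[C@@H]12 | intermediate
31 | 3‑O‑triethylsilyl ether of 30 | C=C1C(=O)O[C@@H]2/C=C(/C)[C@@H](O[Si](CC)(CC)CC)C/C=C(\C)C[C@@H](OC(=O)/C(Br)=C/C)[C@@H]12 | intermediate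
32 | tert‑butyl prop‑2‑enoate | C=CC(=O)OC(C)(C)C | starting material
33 | {[tert‑butyl(dimethyl)silyl]oxy}acetaldehyde | O=CCO[Si](C)(C)C(C)(C)C | starting material
34 | tert‑butyl 4‑{[tert‑butyl(dimethyl)silyl]oxy}‑3‑hydroxy‑2‑methylidenebutanoate (racemic) | C=C(C(=O)OC(C)(C)C)C(O)CO[Si](C)(C)C(C)(C)C | intermediate
35 | tert‑butyl 3‑acetoxy‑4‑{[tert‑butyl(dimethyl)silyl]oxy}‑2‑methylidenebutanoate (racemic) | C=C(C(=O)OC(C)(C)C)C(OC(C)=O)CO[Si](C)(C)C(C)(C)C | intermediate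
36 | tert‑butyl (E)‑2‑(acetoxymethyl)‑4‑{[tert‑butyl(dimethyl)silyl]oxy}but‑2‑enoate | CC(C)(C)OC(=O)/C(=C/CO[Si](C)(C)C(C)(C)C)COC(C)=O | intermediate
37 | trimethylsilyl (E)‑2‑(acetoxymethyl)‑4‑{[tert‑butyl(dimethyl)silyl]oxy}but‑2‑enoate | C[Si](C)(C)OC(=O)/C(=C/CO[Si](C)(C)C(C)(C)C)COC(C)=O | intermediate
38 | (E)‑2‑(acetoxymethyl)‑4‑{[tert‑butyl(dimethyl)silyl]oxy}but‑2‑enoic acid | OC(=O)/C(=C/CO[Si](C)(C)C(C)(C)C)COC(C)=O | intermediate
39 | chloromethyl (E)‑2‑(acetoxymethyl)‑4‑{[tert‑butyl(dimethyl)silyl]oxy}but‑2‑enoate | ClCOC(=O)/C(=C/CO[Si](C)(C)C(C)(C)C)COC(C)=O | intermediate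
40 | iodomethyl (E)‑2‑(acetoxymethyl)‑4‑{[tert‑butyl(dimethyl)silyl]oxy}but‑2‑enoate | ICOC(=O)/C(=C/CO[Si](C)(C)C(C)(C)C)COC(C)=O | intermediate
41 | acyloxymethylzinc iodide from 40 | I[Zn]COC(=O)/C(=C/CO[Si](C)(C)C(C)(C)C)COC(C)=O | intermediate
42 | (3S,6R,7R,8R)‑8‑({(E)‑2‑[({(E)‑2‑(acetoxymethyl)‑4‑[(tert‑butyldimethylsilyl)oxy]but‑2‑enoyl}oxy)methyl]but‑2‑enoyl}oxy)‑3‑[(triethylsilyl)oxy]germacra‑1(10)E,4Z,11(13)‑trien‑12,6‑olide | C=C1C(=O)O[C@@H]2/C=C(/C)[C@@H](O[Si](CC)(CC)CC)C/C=C(\C)C[C@@H](OC(=O)/C(=C/C)COC(=O)/C(=C/CO[Si](C)(C)C(C)(C)C)COC(C)=O)[C@@H]12 | intermediate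
43 | (1R,3S,6R,7R,8R,10R)‑1,10‑epoxide of 42 | C=C1C(=O)O[C@@H]2/C=C(/C)[C@@H](O[Si](CC)(CC)CC)C[C@H]3O[C@]3(C)C[C@@H](OC(=O)/C(=C/C)COC(=O)/C(=C/CO[Si](C)(C)C(C)(C)C)COC(C)=O)[C@@H]12 | intermediate
44 | CNP0193678.1, (1R,3S,6R,7R,8R,10R)‑8‑({(E)‑2‑[({(E)‑2‑(acetoxymethyl)‑4‑hydroxybut‑2‑enoyl}oxy)methyl]but‑2‑enoyl}oxy)‑1,10‑epoxy‑3‑hydroxygermacra‑4Z,11(13)‑dien‑12,6‑olide | C=C1C(=O)O[C@@H]2/C=C(/C)[C@@H](O)C[C@H]3O[C@]3(C)C[C@@H](OC(=O)/C(=C/C)COC(=O)/C(=C/CO)COC(C)=O)[C@@H]12 | target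

**Count**
Total steps: 29. Longest linear sequence: 19 steps (steps 3–15, 18–20, 27–29).

**Steps most likely to fail**

Step 11. The ring closure may be slow or misdirected: the ester tether has to turn into its s‑cis rotamer before the carbanion can reach C7, 6‑endo attack at C8 could compete, and the freed C8 alkoxide could attack the new lactone. Fallback, from 16 back to 20: 16 would be esterified with acrylic acid (DCC, DMAP) to give the acrylate ester F1. F1 would then be treated with PMe3 in t‑BuOH/THF. Conjugate addition of the phosphine gives a β‑phosphonio ester enolate, which alkylates the oxirane at C7 and then expels the phosphine (a Morita–Baylis–Hillman‑type epoxide alkylation, known for enone–epoxide pairs). This would give 20 directly, with the methylene group arising by elimination instead of olefination and without stoichiometric base.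

Step 27. Pd(0) may ionise the allylic carboxylates of 40, 41 or 42 (scrambling or loss of acyloxy groups), the alkenylpalladium may insert into the methylene lactone, or the zinc reagent may be protonated or decompose before transmetalation. Fallback, from 31 back to 42: the one‑carbon unit would be introduced alone by Stille hydroxymethylation of 31 with (tributylstannyl)methanol (Pd2(dba)3, tri(2‑furyl)phosphine, CuI, NMP, 50 °C) to give the hydroxymethyl enoate F5. The two large fragments would then be joined at oxygen by Steglich esterification of F5 with acid 38 (DCC, DMAP), which gives 42.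

Step 14. Oligomerisation or simple reduction may win over ring closure, because the ten‑membered ring has to form across the trans‑fused lactone. Fallback, from 18 back to 23: the ring would be closed before the lactone exists. 18 would be desilylated (TBAF/AcOH, THF) to the primary alcohol F2 and oxidised (TEMPO, PhI(OAc)2) to the aldehyde F3. F3 would be cyclised under the same Ni/Cr conditions to the macrocyclic epoxy phosphonoacetate F4 (C3 epimers). F4 would then undergo the tethered oxirane opening and methylenation (KOtBu, 2.1 equiv; then paraformaldehyde) inside the ring, which gives 23.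

**Further compounds**
F1 | step 11 | (1R,2Z)‑1‑{(2S,3R)‑3‑[(E)‑5‑{[tert‑butyl(dimethyl)silyl]oxy}‑2‑methylpent‑2‑en‑1‑yl]oxiran‑2‑yl}‑3‑iodobut‑2‑en‑1‑yl prop‑2‑enoate | C/C(I)=C/[C@@H](OC(=O)C=C)[C@H]1O[C@@H]1C/C(C)=C/CCO[Si](C)(C)C(C)(C)C
F2 | step 14 | (1R,2Z)‑1‑{(2S,3R)‑3‑[(E)‑5‑hydroxy‑2‑methylpent‑2‑en‑1‑yl]oxiran‑2‑yl}‑3‑iodobut‑2‑en‑1‑yl (diethoxyphosphoryl)acetate | C/C(I)=C/[C@@H](OC(=O)CP(=O)(OCC)OCC)[C@H]1O[C@@H]1C/C(C)=C/CCO
F3 | step 14 | (1R,2Z)‑3‑iodo‑1‑{(2S,3R)‑3‑[(E)‑2‑methyl‑5‑oxopent‑2‑en‑1‑yl]oxiran‑2‑yl}but‑2‑en‑1‑yl (diethoxyphosphoryl)acetate | C/C(I)=C/[C@@H](OC(=O)CP(=O)(OCC)OCC)[C@H]1O[C@@H]1C/C(C)=C/CC=O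
F4 | step 14 | (6R,7S,8R)‑7,8‑epoxy‑3‑hydroxygermacra‑1(10)E,4Z‑dien‑6‑yl (diethoxyphosphoryl)acetate (C3 epimers; carbocycle without C11–C13) | CCOP(=O)(OCC)CC(=O)O[C@@H]1/C=C(/C)C(O)C/C=C(\C)C[C@H]2O[C@@H]21
F5 | step 27 | (3S,6R,7R,8R)‑8‑{[(E)‑2‑(hydroxymethyl)but‑2‑enoyl]oxy}‑3‑[(triethylsilyl)oxy]germacra‑1(10)E,4Z,11(13)‑trien‑12,6‑olide | C=C1C(=O)O[C@@H]2/C=C(/C)[C@@H](O[Si](CC)(CC)CC)C/C=C(\C)C[C@@H](OC(=O)/C(=C/C)CO)[C@@H]12
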